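Labdane numbering is used throughout: ring A = C1–C5 and C10, ring B = C5–C10, side chain C11–C16 on C9, C17 on C8, C18 (α, equatorial) and C19 (β, axial) on C4, C20 on C10.

## The problem

Compound 43 is a labdane: a trans-fused decalin with a (12E)-3-methylpenta-2,4-dienyl chain on C9, an acetate on the 1β-hydroxyl, an icosanoate on the C18 hydroxymethyl and a free tertiary 8α-hydroxyl. Six stereocentres (C1, C4, C5, C8, C9, C10) sit on the ten ring atoms; C4 and C10 are quaternary and flank C5, C8 is a tertiary carbinol, and the methyl groups C17, C19 and C20 stand syn-axial on one face. The centres can control one another in a chain: C8 and C9 are neighbours and can be fixed together by a stereospecific reaction of an alkene, C9 can dictate C10 through allylic strain, C10 and C5 are tied by the ring fusion, C4 follows from an alkene geometry, and C1 can be set last by the shape of the finished ring A. The side chain needs an E trisubstituted alkene inside a conjugated diene, which is best made late from a C12 aldehyde. The sensitive points are the diene (acid, hydrogenation), the tertiary 8-hydroxyl (dehydration, or ring closure onto C12 or C13 once these are electrophilic) and two different esters that must go onto two different hydroxyls and survive all later steps. The feature that opens the route is the oxygen on C1 next to quaternary C10, together with the ester-level carbon C18 on quaternary C4: ring A can be read as the adduct of a 2-oxy-diene C10=C1(O)–C2=C3 and an (E)-2-methyl-enoate C4=C5, with C6–C9 of ring B as the four-carbon tether.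

## Retrosynthesis

Side chain and last protecting group. The O–Si bond of 42 and the alkenes C14=C15 and C12=C13 are cut, leading through enal 40 to aldehyde 38 and the ylides 41 and 39. A single olefination with an allylic ylide would give no control of the C12=C13 geometry, and dehydration of a C13 carbinol would give regio- and stereoisomers; the stabilised formyl ylide 39 should give the E enal. The triethylsilyl ether stays until the end because a free 8-hydroxyl closes onto a C12 aldehyde and can add to the enal. The forward steps must leave two esters untouched.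

Esters and C12. Aldehyde 38 goes back through alcohol 37 and benzyl ether 36 to hydroxy ester 34 and diol 32, with the acyl groups from 35 and 33. The primary C18 hydroxyl and the hindered secondary C1 hydroxyl differ enough for the large acyl group to be placed first. The benzyl ether is removed by hydrogenolysis while the molecule still has no alkene.

Reduction level of ring A. Diol 32 comes from keto ester 31, which is the hydrolysed form of silyl enol ether 30. One hydride reagent serves both carbonyls; the forward step asks for axial delivery at C1.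

Key disconnection. In 30 the bonds C5–C10 and C3–C4 are cut to give the acyclic triene 29. A cationic bicyclisation (cuts C4–C5 and C9–C10) cannot put oxygen on C1, and an intermolecular cycloaddition for ring A alone would leave the crowded C5–C10 bond to be made separately. The intramolecular version makes that bond with the tether's help and closes both rings at once. Triene 29 has two stereocentres and no ring; the forward reaction must give the trans fusion on one diene face.

Diene and dienophile. Triene 29 is the silyl dienol ether of enone 27; the C1–C2 bond is cut to Weinreb amide 24 and vinyl Grignard 25, and the C4=C5 alkene to aldehyde 22 and ylide 23, which leads back to alkene 19. The enoate is installed before the vinyl ketone because a phosphorus ylide would add to the enone. The Weinreb amide is a latent ketone that survives alkene cleavage and olefination.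

C9–C10 bond and the C8/C9 pair. Amide 19 comes via hydroxy amide 17 from lactone 15, and this from hydroxynitrile 12, made from epoxide 10 and nitrile 11. Anti opening of an E epoxide fixes the C8/C9 relationship by geometry. A face-selective addition to C9 next to an existing C8 centre would instead have to tell the C17 methyl from the C7 methylene, which no acyclic model does reliably. The forward step needs an SN2 reaction at a hindered oxirane carbon.

Chain assembly. Epoxide 10 comes from ether 8 and alcohol 6, and 6 from enyne 1, trimethylaluminium 2 and oxirane 3 (bonds C8–C17 and C9–C11). One operation gives the E alkene, the C11–C12–O unit and a butenyl chain whose terminal alkene is the masked C5 aldehyde.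

## Roads not taken

Alternative 1: The C8–C9 bond of ring B is cut. In the forward step, cathodic reduction of the ring A keto enoate A1 gives a ketyl at C8 that adds 6-exo to the enoate β-carbon C9, forming the 8α-hydroxy ester A2.
- Merits: C8 and C9 are made in one step without a stoichiometric metal reductant, and C12 arrives as an ester, one reduction away from the aldehyde. In this respect it is better than the chosen plan, which spends a benzyl ether, a hydrogenolysis and an oxidation on C12.
- Weak points: A1 already holds C1, C4, C5 and C10, including both quaternary carbons around C5, and these must be assembled on a single ring without help from the step itself. The key step forms only one bond and one ring. The enoate β-carbon is neopentyl, and the required C8 epimer puts the new methyl axial and syn to C20.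
- Comparison: the chosen plan gives up the end-game advantage but creates C4, C5 and C10 and both rings in one event from a chain with two stereocentres.

Alternative 2: The bonds C4–C5 and C9–C10 and the C8–O bond are cut. A Lewis acid opens the epoxide of the acyclic epoxy acid A3; two alkenes and the carboxyl follow in a chair–chair cascade to the hydroxy lactone A4.
- Merits: in skeletal step economy this is clearly better than the chosen plan. The precursor is a short-made polyene, and one step gives rings A and B, the lactone, five stereocentres with the syn-axial methyl groups, and C12 at the acid level.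
- Weak points: the epoxide necessarily leaves the ring A hydroxyl on C3. The target has nothing on C3 and needs oxygen on C1, an unactivated methylene next to quaternary C10, so A4 would need a deoxygenation and a multi-step oxygen transposition with its own stereochemical problem at C1. Such cascades also tend to stop partly at monocyclic products.
- Comparison: the chosen plan is longer to the decalin but puts the oxygen on C1 from the start, as the donor of the diene.

Alternative 3: The C5–C10 bond is cut across a ten-membered ring. A Lewis acid activates the trans epoxide of the cyclodecanone A5, and the C5 enol carbon attacks C10 to give the hydroxy decalone A6.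
- Merits: the epoxide geometry is passed on stereospecifically to the 1β-hydroxyl and the C20 methyl. This is better than the chosen plan, which relies on the facial preference of a hydride at C1.
- Weak points: A5 is a medium ring with an E trisubstituted epoxide and three further stereocentres, and needs a macrocyclisation and a face-selective epoxidation. The new bond joins a carbon next to quaternary C4 to a fully substituted epoxide carbon. The C6 ketone can also enolise towards C7, the epoxide can rearrange by hydride shift, and the C6 carbonyl of A6 must later be removed.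
- Comparison: the chosen plan sets one centre less securely (C1) but has an acyclic precursor made by standard reactions and leaves no extra functional group to remove.

Key step: step 12

Remark on the chemistry: the Shi ketone made from D-fructose is assumed to give the (8R,9R)-epoxide 10 from the E trisubstituted alkene of 8, as with other such alkenes; compounds 12–27 are carried as mixtures of C10 epimers, which converge in 29.

Step 1
Reactants: 1 hex-1-en-5-yne; 2 trimethylaluminium; 3 oxirane
Product: 6 (3E)-4-methylocta-3,7-dien-1-ol, via alkenyldimethylalane 4 (not isolated), via lithium alkenylalanate 5 (not isolated)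
Conditions: AlMe3 (2 equiv), Cp2ZrCl2 (0.2 equiv), CH2Cl2, 0 °C → rt; volatiles off, hexane; n-BuLi, −78 → 0 °C; oxirane, THF, −78 °C → rt; aq. HCl
Reagents that add atoms: trimethylaluminium, C[Al](C)C (the C17 methyl); oxirane, C1CO1 (C11, C12 and the oxygen)
Why: Zirconium-catalysed carboalumination of a terminal alkyne (Negishi) adds methyl and aluminium syn with methyl on the inner carbon, so the C8=C9 alkene is fixed as E; the alanate then opens oxirane with retention of the alkene geometry. The isolated terminal alkene should be left alone because carboalumination of alkenes with this catalyst is much slower.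

Step 2
Reactants: 6 (3E)-4-methylocta-3,7-dien-1-ol; 7 benzyl bromide
Product: 8 benzyl (3E)-4-methylocta-3,7-dien-1-yl ether
Conditions: NaH, Bu4NI (cat.), THF, 0 °C → rt
Reagents that add atoms: benzyl bromide, BrCc1ccccc1
Why: Williamson ether synthesis on a primary alkoxide; the benzyl group later leaves by hydrogenolysis at a stage without alkenes.

Step 3
Reactants: 8 benzyl (3E)-4-methylocta-3,7-dien-1-yl ether; 9 potassium peroxymonosulfate
Product: 10 (2R,3R)-2-[2-(benzyloxy)ethyl]-3-(but-3-en-1-yl)-3-methyloxirane
Conditions: D-fructose-derived Shi ketone (0.3 equiv), KHSO5 (as 2KHSO5·KHSO4·K2SO4), K2CO3, Bu4NHSO4, MeCN/CH2(OMe)2/aq. Na2B4O7, 0 °C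
Reagents that add atoms: potassium peroxymonosulfate, [K+].[O-]S(=O)(=O)OO
Why: Shi asymmetric epoxidation: the chiral dioxirane transfers oxygen through a spiro transition state to one face of the E trisubstituted alkene, which sets C8 for good and C9 provisionally. The monosubstituted terminal alkene is a poor substrate for this oxidant and should remain.

Step 4
Reactants: 10 (2R,3R)-2-[2-(benzyloxy)ethyl]-3-(but-3-en-1-yl)-3-methyloxirane; 11 propanenitrile
Product: 12 (3R,4R)-3-[2-(benzyloxy)ethyl]-4-hydroxy-2,4-dimethyloct-7-enenitrile (both C2 epimers)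
Conditions: LiN(iPr)2 (2.2 equiv), 11 (2.5 equiv), THF, −78 °C; then 10, −78 → 45 °C; aq. NH4Cl
Reagents that add atoms: propanenitrile, CCC#N
Why: Alkylation of a metalated nitrile by an epoxide: SN2 attack at the less substituted oxirane carbon C9 with inversion, while C8 keeps its oxygen and configuration. Because the alkene was E, the anti opening gives the 8R,9R pair of the target without any need to tell C17 from C7; C10 forms as a mixture that is erased later.

Step 5
Reactants: 12 (3R,4R)-3-[2-(benzyloxy)ethyl]-4-hydroxy-2,4-dimethyloct-7-enenitrile; 13 water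
Product: 15 (4R,5R)-4-[2-(benzyloxy)ethyl]-5-(but-3-en-1-yl)-3,5-dimethyloxolan-2-one (both C3 epimers), via hydroxy acid 14 (not isolated)
Conditions: KOH, HOCH2CH2OH/H2O, 120 °C; then 2 M HCl, rt
Reagents that add atoms: water, O
Why: Alkaline nitrile hydrolysis, helped by the neighbouring alkoxide, followed by lactonisation on acidification; the γ-hydroxy acid with a fully substituted carbinol carbon should close spontaneously. No defined stereocentre is touched.

Step 6
Reactants: 15 (4R,5R)-4-[2-(benzyloxy)ethyl]-5-(but-3-en-1-yl)-3,5-dimethyloxolan-2-one; 16 N,O-dimethylhydroxylamine hydrochloride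
Product: 17 (3R,4R)-3-[2-(benzyloxy)ethyl]-4-hydroxy-N-methoxy-N,2,4-trimethyloct-7-enamide
Conditions: AlMe3 (3 equiv), 16 (3 equiv), CH2Cl2, 0 °C → rt; aq. potassium sodium tartrate (KNaC4H4O6)
Reagents that add atoms: N,O-dimethylhydroxylamine hydrochloride, CNOC.Cl
Why: Weinreb aminolysis of a lactone by an aluminium amide; formation of the aluminium alkoxide drives the ring opening. The product is used at once because it can close back to the lactone.

Step 7
Reactants: 17 (3R,4R)-3-[2-(benzyloxy)ethyl]-4-hydroxy-N-methoxy-N,2,4-trimethyloct-7-enamide; 18 triethylsilyl trifluoromethanesulfonate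
Product: 19 (3R,4R)-3-[2-(benzyloxy)ethyl]-N-methoxy-N,2,4-trimethyl-4-(triethylsilyloxy)oct-7-enamide
Conditions: TESOTf, 2,6-lutidine, CH2Cl2, −78 → 0 °C
Reagents that add atoms: triethylsilyl trifluoromethanesulfonate, CC[Si](CC)(CC)OS(=O)(=O)C(F)(F)F
Why: Silylation of a tertiary alcohol with a silyl triflate; it blocks relactonisation and protects the 8-hydroxyl up to the last step.

Step 8
Reactants: 19 (3R,4R)-3-[2-(benzyloxy)ethyl]-N-methoxy-N,2,4-trimethyl-4-(triethylsilyloxy)oct-7-enamide; 20 sodium periodate
Product: 22 (3R,4R)-3-[2-(benzyloxy)ethyl]-N-methoxy-N,2,4-trimethyl-7-oxo-4-(triethylsilyloxy)heptanamide, via vicinal diol 21 (not isolated)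
Conditions: OsO4 (2 mol%), NaIO4 (4 equiv), 2,6-lutidine, dioxane/H2O, rt
Reagents that add atoms: sodium periodate, [Na+].[O-]I(=O)(=O)=O (oxygen, handed on through catalytic OsO4)
Why: Johnson–Lemieux cleavage of the only alkene in the molecule: dihydroxylation then periodate cleavage gives the C5 aldehyde. The buffered conditions should spare the silyl and benzyl ethers.

Step 9
Reactants: 22 (3R,4R)-3-[2-(benzyloxy)ethyl]-N-methoxy-N,2,4-trimethyl-7-oxo-4-(triethylsilyloxy)heptanamide; 23 methyl 2-(triphenylphosphoranylidene)propanoate
Product: 24 methyl (2E,6R,7R)-7-[2-(benzyloxy)ethyl]-9-[methoxy(methyl)amino]-2,6,8-trimethyl-9-oxo-6-(triethylsilyloxy)non-2-enoate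
Conditions: 23 (1.3 equiv), CH2Cl2, rt → 40 °C
Reagents that add atoms: methyl 2-(triphenylphosphoranylidene)propanoate, COC(=O)C(C)=P(c1ccccc1)(c1ccccc1)c1ccccc1
Why: Wittig reaction of a stabilised ylide with an aliphatic aldehyde, which should give the E enoate (ester cis to H-5); this geometry later fixes C4.

Step 10
Reactants: 24 methyl (2E,6R,7R)-7-[2-(benzyloxy)ethyl]-9-[methoxy(methyl)amino]-2,6,8-trimethyl-9-oxo-6-(triethylsilyloxy)non-2-enoate; 25 vinylmagnesium bromide
Product: 27 methyl (2E,6R,7R)-7-[2-(benzyloxy)ethyl]-2,6,8-trimethyl-9-oxo-6-(triethylsilyloxy)undeca-2,10-dienoate, via magnesium hemiaminal chelate 26 (not isolated)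
Conditions: CH2=CHMgBr (1.5 equiv), THF, −40 → 0 °C; cold 1 M HCl
Reagents that add atoms: vinylmagnesium bromide, C=C[Mg]Br
Why: Weinreb ketone synthesis: the chelated tetrahedral adduct holds until work-up, so addition stops at the ketone. The trisubstituted conjugated methyl ester is much less electrophilic at this temperature, and the acidic quench keeps the released amine from adding to the enone.

Step 11
Reactants: 27 methyl (2E,6R,7R)-7-[2-(benzyloxy)ethyl]-2,6,8-trimethyl-9-oxo-6-(triethylsilyloxy)undeca-2,10-dienoate; 28 tert-butyldimethylsilyl trifluoromethanesulfonate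
Product: 29 methyl (2E,6R,7R,8Z)-7-[2-(benzyloxy)ethyl]-9-[tert-butyl(dimethyl)silyloxy]-2,6,8-trimethyl-6-(triethylsilyloxy)undeca-2,8,10-trienoate
Conditions: TBSOTf (1.5 equiv), Et3N (3 equiv), CH2Cl2, −78 → 0 °C
Reagents that add atoms: tert-butyldimethylsilyl trifluoromethanesulfonate, CC(C)(C)[Si](C)(C)OS(=O)(=O)C(F)(F)F
Why: Soft enolisation of the vinyl ketone with silyl triflate and amine towards its only enolisable carbon C10 gives the 2-silyloxydiene, and both C10 epimers converge. The branched C9 substituent should prefer the position cis to the silyloxy group over the one cis to the vinyl group (less allylic strain), which is the Z isomer with the tether on the outer side of the diene.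

Step 12
Reactants: 29 methyl (2E,6R,7R,8Z)-7-[2-(benzyloxy)ethyl]-9-[tert-butyl(dimethyl)silyloxy]-2,6,8-trimethyl-6-(triethylsilyloxy)undeca-2,8,10-trienoate
Product: 30 methyl 12-(benzyloxy)-1-[tert-butyl(dimethyl)silyloxy]-8α-(triethylsilyloxy)-13,14,15,16-tetranorlabd-1-en-18-oate (trans-decalin with 5α-H 9α-H 10β-methyl 4β-methyl)
Conditions: PhMe (0.01 M, degassed), BHT (cat.), sealed tube, 180 °C
Reagents that add atoms: none
Why: Thermal, concerted but asynchronous [4+2] cycloaddition of the electron-rich 2-silyloxydiene C10=C1(OTBS)–C2=C3 with the tethered (E)-2-methyl-enoate C4=C5; the nucleophilic diene end C10 pairs with the enoate β-carbon C5, and C3 with C4. The closest known reaction type is the thermal type 1 intramolecular Diels–Alder reaction of 1,7,9-decatrienes that carry a 2-silyloxydiene. Ring A closes as the six-membered cycloadduct ring (bonds C5–C10 and C3–C4), and ring B closes as the six-membered tether ring through the same C5–C10 bond, with C6–C9 in a chair. C10 is controlled by C9: allylic 1,3-strain with the C1 silyloxy group holds H-9 in the diene plane, so the tether carbon C8 and with it the dienophile can reach only one diene face, which places the C20 methyl anti to H-9. C5 follows from the orientation of the dienophile: with the tether on the outer position of C10, the chair tether with the triethylsilyloxy group equatorial and the ester endo leads to the trans ring fusion. C4 is set by the alkene geometry, since suprafacial addition keeps the ester cis to H-5 (equatorial C18, axial C19). The step needs the trans fusion and one diene face; the face rests on allylic strain and is the safer of the two, while the fusion rests on the endo and chair preferences. The silyl enol ether left at C1=C2 is the masked C1 ketone.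

Step 13
Reactants: 30 methyl 12-(benzyloxy)-1-[tert-butyl(dimethyl)silyloxy]-8α-(triethylsilyloxy)-13,14,15,16-tetranorlabd-1-en-18-oate
Product: 31 methyl 12-(benzyloxy)-1-oxo-8α-(triethylsilyloxy)-13,14,15,16-tetranorlabdan-18-oate
Conditions: TBAF, AcOH, THF, 0 °C
Reagents that add atoms: none
Why: Fluoride cleavage of a silyl enol ether with protonation at C2; the enol ether should react far faster than the hindered tertiary triethylsilyl ether.

Step 14
Reactants: 31 methyl 12-(benzyloxy)-1-oxo-8α-(triethylsilyloxy)-13,14,15,16-tetranorlabdan-18-oate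
Product: 32 12-(benzyloxy)-8α-(triethylsilyloxy)-13,14,15,16-tetranorlabdane-1β,18-diol
Conditions: LiAlH4, THF, −20 °C → rt
Reagents that add atoms: none
Why: Hydride reduction of ketone and ester in one operation. The small hydride should attack C1 axially from the α face, because the equatorial path is blocked by the axial C20 methyl on the neighbouring C10 and by C11; this gives the equatorial 1β-alcohol.

Step 15
Reactants: 32 12-(benzyloxy)-8α-(triethylsilyloxy)-13,14,15,16-tetranorlabdane-1β,18-diol; 33 icosanoyl chloride
Product: 34 12-(benzyloxy)-1β-hydroxy-8α-(triethylsilyloxy)-13,14,15,16-tetranorlabdan-18-yl icosanoate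
Conditions: 33 (1.05 equiv), pyridine, DMAP (cat.), CH2Cl2, −20 → 0 °C
Reagents that add atoms: icosanoyl chloride, CCCCCCCCCCCCCCCCCCCC(=O)Cl
Why: Site-selective acylation: the primary C18 hydroxyl should react well before the secondary C1 hydroxyl, which is wedged between quaternary C10 and C11.

Step 16
Reactants: 34 12-(benzyloxy)-1β-hydroxy-8α-(triethylsilyloxy)-13,14,15,16-tetranorlabdan-18-yl icosanoate; 35 acetic anhydride
Product: 36 1β-acetoxy-12-(benzyloxy)-8α-(triethylsilyloxy)-13,14,15,16-tetranorlabdan-18-yl icosanoate
Conditions: Ac2O, Et3N, DMAP, CH2Cl2, rt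
Reagents that add atoms: acetic anhydride, CC(=O)OC(C)=O
Why: DMAP-catalysed acetylation of the remaining secondary alcohol; the tertiary silyl ether and the long-chain ester are inert.

Step 17
Reactants: 36 1β-acetoxy-12-(benzyloxy)-8α-(triethylsilyloxy)-13,14,15,16-tetranorlabdan-18-yl icosanoate
Product: 37 1β-acetoxy-12-hydroxy-8α-(triethylsilyloxy)-13,14,15,16-tetranorlabdan-18-yl icosanoate
Conditions: H2 (1 atm), Pd/C, EtOAc, rt
Reagents that add atoms: none
Why: Hydrogenolysis of the benzyl ether, placed here because the molecule has no alkene at this stage; the neutral aprotic solvent keeps the silyl ether.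

Step 18
Reactants: 37 1β-acetoxy-12-hydroxy-8α-(triethylsilyloxy)-13,14,15,16-tetranorlabdan-18-yl icosanoate
Product: 38 1β-acetoxy-12-oxo-8α-(triethylsilyloxy)-13,14,15,16-tetranorlabdan-18-yl icosanoate
Conditions: Dess–Martin periodinane, NaHCO3, CH2Cl2, rt
Reagents that add atoms: none
Why: Dess–Martin oxidation of the primary alcohol to the C12 aldehyde under buffered neutral conditions; the silyl ether on C8 prevents lactol formation.

Step 19
Reactants: 38 1β-acetoxy-12-oxo-8α-(triethylsilyloxy)-13,14,15,16-tetranorlabdan-18-yl icosanoate; 39 2-(triphenylphosphoranylidene)propanal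
Product: 40 (12E)-1β-acetoxy-14-oxo-8α-(triethylsilyloxy)-15-norlabd-12-en-18-yl icosanoate
Conditions: 39 (1.5 equiv), PhMe, 90 °C
Reagents that add atoms: 2-(triphenylphosphoranylidene)propanal, CC(C=O)=P(c1ccccc1)(c1ccccc1)c1ccccc1
Why: Wittig reaction with a stabilised formyl ylide, which should give the E trisubstituted enal; the product enal is less reactive than the starting aldehyde, so a second olefination is slow.

Step 20
Reactants: 40 (12E)-1β-acetoxy-14-oxo-8α-(triethylsilyloxy)-15-norlabd-12-en-18-yl icosanoate; 41 methyltriphenylphosphonium bromide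
Product: 42 (12E)-1β-acetoxy-8α-(triethylsilyloxy)labda-12,14-dien-18-yl icosanoate
Conditions: 41, KOtBu, THF, 0 °C; then 40, −78 → 0 °C
Reagents that add atoms: methyltriphenylphosphonium bromide, C[P+](c1ccccc1)(c1ccccc1)c1ccccc1.[Br-]
Why: Wittig methylenation at the aldehyde carbonyl completes the diene without touching the C12=C13 geometry; the two hindered esters should not react with the ylide at low temperature.

Step 21
Reactants: 42 (12E)-1β-acetoxy-8α-(triethylsilyloxy)labda-12,14-dien-18-yl icosanoate
Product: 43 (12E)-1β-acetoxy-8α-hydroxylabda-12,14-dien-18-yl icosanoate (CNP0288884.2)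
Conditions: TBAF, AcOH, THF, rt → 40 °C
Reagents that add atoms: none
Why: Fluoride cleavage of the tertiary silyl ether; the acetic acid buffer avoids both strong acid (ring closure of the 8-hydroxyl onto the diene) and strong base (acyl loss).

Compound list

1 | hex-1-en-5-yne | C=CCCC#C | starting material
2 | trimethylaluminium | C[Al](C)C | starting material
3 | oxirane | C1CO1 | starting material
4 | dimethyl[(1E)-2-methylhexa-1,5-dien-1-yl]alane | C=CCC/C(C)=C/[Al](C)C | intermediate (not isolated)
5 | lithium butyl(dimethyl)[(1E)-2-methylhexa-1,5-dien-1-yl]alanate | [Li+].C=CCC/C(C)=C/[Al-](C)(C)CCCC | intermediate (not isolated)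
6 | (3E)-4-methylocta-3,7-dien-1-ol | OCC/C=C(\C)CCC=C | intermediate
7 | benzyl bromide | BrCc1ccccc1 | starting material
8 | benzyl (3E)-4-methylocta-3,7-dien-1-yl ether | C=CCC/C(C)=C/CCOCc1ccccc1 | intermediate
9 | potassium peroxymonosulfate | [K+].[O-]S(=O)(=O)OO | starting material
10 | (2R,3R)-2-[2-(benzyloxy)ethyl]-3-(but-3-en-1-yl)-3-methyloxirane | C=CCC[C@@]1(C)O[C@@H]1CCOCc1ccccc1 | intermediate
11 | propanenitrile | CCC#N | starting material
12 | (3R,4R)-3-[2-(benzyloxy)ethyl]-4-hydroxy-2,4-dimethyloct-7-enenitrile, both C2 epimers | N#CC(C)[C@@H](CCOCc1ccccc1)[C@](C)(O)CCC=C | intermediate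
13 | water | O | starting material
14 | (3R,4R)-3-[2-(benzyloxy)ethyl]-4-hydroxy-2,4-dimethyloct-7-enoic acid, both C2 epimers | OC(=O)C(C)[C@@H](CCOCc1ccccc1)[C@](C)(O)CCC=C | intermediate (not isolated)
15 | (4R,5R)-4-[2-(benzyloxy)ethyl]-5-(but-3-en-1-yl)-3,5-dimethyloxolan-2-one, both C3 epimers | CC1[C@@H](CCOCc2ccccc2)[C@](C)(OC1=O)CCC=C | intermediate
16 | N,O-dimethylhydroxylamine hydrochloride | CNOC.Cl | starting material
17 | (3R,4R)-3-[2-(benzyloxy)ethyl]-4-hydroxy-N-methoxy-N,2,4-trimethyloct-7-enamide, both C2 epimers | CON(C)C(=O)C(C)[C@@H](CCOCc1ccccc1)[C@](C)(O)CCC=C | intermediate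
18 | triethylsilyl trifluoromethanesulfonate | CC[Si](CC)(CC)OS(=O)(=O)C(F)(F)F | starting material
19 | (3R,4R)-3-[2-(benzyloxy)ethyl]-N-methoxy-N,2,4-trimethyl-4-(triethylsilyloxy)oct-7-enamide, both C2 epimers | CON(C)C(=O)C(C)[C@@H](CCOCc1ccccc1)[C@](C)(O[Si](CC)(CC)CC)CCC=C | intermediate
20 | sodium periodate | [Na+].[O-]I(=O)(=O)=O | starting material
21 | (3R,4R)-3-[2-(benzyloxy)ethyl]-7,8-dihydroxy-N-methoxy-N,2,4-trimethyl-4-(triethylsilyloxy)octanamide, epimers at C2 and C7 | CON(C)C(=O)C(C)[C@@H](CCOCc1ccccc1)[C@](C)(O[Si](CC)(CC)CC)CCC(O)CO | intermediate (not isolated)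
22 | (3R,4R)-3-[2-(benzyloxy)ethyl]-N-methoxy-N,2,4-trimethyl-7-oxo-4-(triethylsilyloxy)heptanamide, both C2 epimers | CON(C)C(=O)C(C)[C@@H](CCOCc1ccccc1)[C@](C)(O[Si](CC)(CC)CC)CCC=O | intermediate
23 | methyl 2-(triphenylphosphoranylidene)propanoate | COC(=O)C(C)=P(c1ccccc1)(c1ccccc1)c1ccccc1 | starting material
24 | methyl (2E,6R,7R)-7-[2-(benzyloxy)ethyl]-9-[methoxy(methyl)amino]-2,6,8-trimethyl-9-oxo-6-(triethylsilyloxy)non-2-enoate, both C8 epimers | CON(C)C(=O)C(C)[C@@H](CCOCc1ccccc1)[C@](C)(O[Si](CC)(CC)CC)CC/C=C(\C)C(=O)OC | intermediate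
25 | vinylmagnesium bromide | C=C[Mg]Br | starting material
26 | bromomagnesium hemiaminal chelate of 24 with the vinyl group on the former amide carbon | C=CC(O[Mg]Br)(N(C)OC)C(C)[C@@H](CCOCc1ccccc1)[C@](C)(O[Si](CC)(CC)CC)CC/C=C(\C)C(=O)OC | intermediate (not isolated)
27 | methyl (2E,6R,7R)-7-[2-(benzyloxy)ethyl]-2,6,8-trimethyl-9-oxo-6-(triethylsilyloxy)undeca-2,10-dienoate, both C8 epimers | C=CC(=O)C(C)[C@@H](CCOCc1ccccc1)[C@](C)(O[Si](CC)(CC)CC)CC/C=C(\C)C(=O)OC | intermediate
28 | tert-butyldimethylsilyl trifluoromethanesulfonate | CC(C)(C)[Si](C)(C)OS(=O)(=O)C(F)(F)F | starting material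
29 | methyl (2E,6R,7R,8Z)-7-[2-(benzyloxy)ethyl]-9-[tert-butyl(dimethyl)silyloxy]-2,6,8-trimethyl-6-(triethylsilyloxy)undeca-2,8,10-trienoate | C=C/C(O[Si](C)(C)C(C)(C)C)=C(\C)[C@@H](CCOCc1ccccc1)[C@](C)(O[Si](CC)(CC)CC)CC/C=C(\C)C(=O)OC | intermediate (key-step precursor)
30 | methyl 12-(benzyloxy)-1-[tert-butyl(dimethyl)silyloxy]-8α-(triethylsilyloxy)-13,14,15,16-tetranorlabd-1-en-18-oate | c1ccccc1COCC[C@@H]1[C@@]2(C)C(O[Si](C)(C)C(C)(C)C)=CC[C@@](C)(C(=O)OC)[C@@H]2CC[C@@]1(C)O[Si](CC)(CC)CC | intermediate (key-step product)
31 | methyl 12-(benzyloxy)-1-oxo-8α-(triethylsilyloxy)-13,14,15,16-tetranorlabdan-18-oate | c1ccccc1COCC[C@@H]1[C@@]2(C)C(=O)CC[C@@](C)(C(=O)OC)[C@@H]2CC[C@@]1(C)O[Si](CC)(CC)CC | intermediate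
32 | 12-(benzyloxy)-8α-(triethylsilyloxy)-13,14,15,16-tetranorlabdane-1β,18-diol | c1ccccc1COCC[C@@H]1[C@@]2(C)[C@H](O)CC[C@@](C)(CO)[C@@H]2CC[C@@]1(C)O[Si](CC)(CC)CC | intermediate
33 | icosanoyl chloride | CCCCCCCCCCCCCCCCCCCC(=O)Cl | starting material
34 | 12-(benzyloxy)-1β-hydroxy-8α-(triethylsilyloxy)-13,14,15,16-tetranorlabdan-18-yl icosanoate | c1ccccc1COCC[C@@H]1[C@@]2(C)[C@H](O)CC[C@@](C)(COC(=O)CCCCCCCCCCCCCCCCCCC)[C@@H]2CC[C@@]1(C)O[Si](CC)(CC)CC | intermediate
35 | acetic anhydride | CC(=O)OC(C)=O | starting material
36 | 1β-acetoxy-12-(benzyloxy)-8α-(triethylsilyloxy)-13,14,15,16-tetranorlabdan-18-yl icosanoate | c1ccccc1COCC[C@@H]1[C@@]2(C)[C@H](OC(C)=O)CC[C@@](C)(COC(=O)CCCCCCCCCCCCCCCCCCC)[C@@H]2CC[C@@]1(C)O[Si](CC)(CC)CC | intermediate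
37 | 1β-acetoxy-12-hydroxy-8α-(triethylsilyloxy)-13,14,15,16-tetranorlabdan-18-yl icosanoate | OCC[C@@H]1[C@@]2(C)[C@H](OC(C)=O)CC[C@@](C)(COC(=O)CCCCCCCCCCCCCCCCCCC)[C@@H]2CC[C@@]1(C)O[Si](CC)(CC)CC | intermediate
38 | 1β-acetoxy-12-oxo-8α-(triethylsilyloxy)-13,14,15,16-tetranorlabdan-18-yl icosanoate | O=CC[C@@H]1[C@@]2(C)[C@H](OC(C)=O)CC[C@@](C)(COC(=O)CCCCCCCCCCCCCCCCCCC)[C@@H]2CC[C@@]1(C)O[Si](CC)(CC)CC | intermediate
39 | 2-(triphenylphosphoranylidene)propanal | CC(C=O)=P(c1ccccc1)(c1ccccc1)c1ccccc1 | starting material
40 | (12E)-1β-acetoxy-14-oxo-8α-(triethylsilyloxy)-15-norlabd-12-en-18-yl icosanoate | O=C/C(C)=C/C[C@@H]1[C@@]2(C)[C@H](OC(C)=O)CC[C@@](C)(COC(=O)CCCCCCCCCCCCCCCCCCC)[C@@H]2CC[C@@]1(C)O[Si](CC)(CC)CC | intermediate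
41 | methyltriphenylphosphonium bromide | C[P+](c1ccccc1)(c1ccccc1)c1ccccc1.[Br-] | starting material
42 | (12E)-1β-acetoxy-8α-(triethylsilyloxy)labda-12,14-dien-18-yl icosanoate | C=C/C(C)=C/C[C@@H]1[C@@]2(C)[C@H](OC(C)=O)CC[C@@](C)(COC(=O)CCCCCCCCCCCCCCCCCCC)[C@@H]2CC[C@@]1(C)O[Si](CC)(CC)CC | intermediate
43 | (12E)-1β-acetoxy-8α-hydroxylabda-12,14-dien-18-yl icosanoate (CNP0288884.2) | C=C/C(C)=C/C[C@@H]1[C@@]2(C)[C@H](OC(C)=O)CC[C@@](C)(COC(=O)CCCCCCCCCCCCCCCCCCC)[C@@H]2CC[C@@]1(C)O | target

Total step count: 21. Longest linear sequence: 21 steps (1 → 43); all other reactants are bought.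

Least certain steps

Step 12 (key step). Three processes can divert material. Enolisation in step 11 may give part of the dienol ether with the tether on the inner side of the diene, and that isomer cannot reach the trans-fused transition state. Endo/exo discrimination in a decatriene is not large, and a methyl group on the dienophile weakens the endo preference of the ester, so cis-fused adduct may form. At the temperature needed for a diene with a fully substituted terminus, a [1,5]-hydrogen shift from the inner C20 methyl can isomerise the diene. The fallback forms the same two bonds stepwise as an anionic double Michael reaction. It sets out from enone 27: LiN(SiMe3)2 in THF at −78 °C gives the lithium cross-conjugated dienolate F1, whose C10 adds to C5 of the enoate and closes ring B to the lithium ester enolate F2. This adds through C4 to C3 of the vinyl ketone and closes ring A, and protonation comes back to the route at ketone 31. Enol ether geometry and heating no longer matter; the ring fusion would then be decided by a chelated chair-like addition.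

Step 4. The SN2 reaction takes place at a secondary oxirane carbon next to a fully substituted one, so it may be slow, and the basic secondary carbanion may instead isomerise the epoxide to an allylic alcohol. The fallback uses the smaller primary nitrile anion and adds the methyl group later. It sets out from epoxide 10: LiCH2CN (from acetonitrile and n-BuLi) should give (3S,4R)-3-[2-(benzyloxy)ethyl]-4-hydroxy-4-methyloct-7-enenitrile F3. Hydrolysis and acidification as in step 5 give (4R,5R)-4-[2-(benzyloxy)ethyl]-5-(but-3-en-1-yl)-5-methyloxolan-2-one F4, and enolate methylation (LiN(iPr)2, MeI, THF, −78 °C) comes back at lactone 15.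

Step 10. The Weinreb amide is branched at both the α and the β carbon, so addition may be slow enough for the Grignard reagent to attack the enoate as well; the released amine can also add to the product enone. The fallback separates reduction and carbon–carbon bond formation. It sets out from amide 24: Cp2Zr(H)Cl in THF reduces the amide, in the presence of the ester, to the aldehyde methyl (2E,6R,7R)-7-[2-(benzyloxy)ethyl]-2,6,8-trimethyl-9-oxo-6-(triethylsilyloxy)non-2-enoate F5. CH2=CHMgBr at −78 °C adds to the aldehyde only and gives the allylic alcohol methyl (2E,6R,7R)-7-[2-(benzyloxy)ethyl]-9-hydroxy-2,6,8-trimethyl-6-(triethylsilyloxy)undeca-2,10-dienoate F6, and Dess–Martin oxidation comes back at enone 27.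

Step 14. Facial selectivity of hydride delivery at C1 may be poor: the axial path passes three syn-axial hydrogens (on C3, C5 and C9) and the equatorial alcohol is compressed against C11, so some 1α-alcohol may form. The fallback sets C1 under thermodynamic control by electron transfer. It sets out from ketone 31: SmI2 in THF/i-PrOH reduces the ketone through its ketyl to the more stable equatorial alcohol, methyl 12-(benzyloxy)-1β-hydroxy-8α-(triethylsilyloxy)-13,14,15,16-tetranorlabdan-18-oate F7, and leaves the ester. LiAlH4 then reduces the ester and comes back at diol 32.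

Step 21. Cleavage of a hindered tertiary silyl ether may be slow; forcing it risks acid-promoted ring closure of the freed 8-hydroxyl onto the diene, or fluoride-promoted loss of an acyl group. The fallback frees the hydroxyl before the diene exists. It sets out from aldehyde 38: HF·pyridine in THF removes the silyl group and the hydroxy aldehyde closes to the lactol 1β-acetoxy-12-hydroxy-8α,12-epoxy-13,14,15,16-tetranorlabdan-18-yl icosanoate F8. A Wittig reaction of its open form with ylide 39 gives the hydroxy enal (12E)-1β-acetoxy-8α-hydroxy-14-oxo-15-norlabd-12-en-18-yl icosanoate F9, and methylenation with the ylide from 41 and KOtBu comes back at target 43.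

Further compounds

F1 | step 12 | lithium cross-conjugated dienolate of enone 27 (C10=C1 enolate, geometry open) | C=CC(O[Li])=C(C)[C@@H](CCOCc1ccccc1)[C@](C)(O[Si](CC)(CC)CC)CC/C=C(\C)C(=O)OC
F2 | step 12 | ring B lithium ester enolate after the first Michael addition (C5–C10 bond formed, vinyl ketone on C10) | c1ccccc1COCC[C@@H]1[C@@](C)(C(=O)C=C)[C@H](C(C)=C(OC)O[Li])CC[C@@]1(C)O[Si](CC)(CC)CC
F3 | step 4 | (3S,4R)-3-[2-(benzyloxy)ethyl]-4-hydroxy-4-methyloct-7-enenitrile | N#CC[C@@H](CCOCc1ccccc1)[C@](C)(O)CCC=C
F4 | step 4 | (4R,5R)-4-[2-(benzyloxy)ethyl]-5-(but-3-en-1-yl)-5-methyloxolan-2-one | C1[C@@H](CCOCc2ccccc2)[C@](C)(OC1=O)CCC=C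
F5 | step 10 | methyl (2E,6R,7R)-7-[2-(benzyloxy)ethyl]-2,6,8-trimethyl-9-oxo-6-(triethylsilyloxy)non-2-enoate, both C8 epimers | O=CC(C)[C@@H](CCOCc1ccccc1)[C@](C)(O[Si](CC)(CC)CC)CC/C=C(\C)C(=O)OC
F6 | step 10 | methyl (2E,6R,7R)-7-[2-(benzyloxy)ethyl]-9-hydroxy-2,6,8-trimethyl-6-(triethylsilyloxy)undeca-2,10-dienoate, epimers at C8 and C9 | C=CC(O)C(C)[C@@H](CCOCc1ccccc1)[C@](C)(O[Si](CC)(CC)CC)CC/C=C(\C)C(=O)OC
F7 | step 14 | methyl 12-(benzyloxy)-1β-hydroxy-8α-(triethylsilyloxy)-13,14,15,16-tetranorlabdan-18-oate | c1ccccc1COCC[C@@H]1[C@@]2(C)[C@H](O)CC[C@@](C)(C(=O)OC)[C@@H]2CC[C@@]1(C)O[Si](CC)(CC)CC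
F8 | step 21 | 1β-acetoxy-12-hydroxy-8α,12-epoxy-13,14,15,16-tetranorlabdan-18-yl icosanoate (lactol, both C12 anomers) | OC1C[C@@H]2[C@@]3(C)[C@H](OC(C)=O)CC[C@@](C)(COC(=O)CCCCCCCCCCCCCCCCCCC)[C@@H]3CC[C@@]2(C)O1
F9 | step 21 | (12E)-1β-acetoxy-8α-hydroxy-14-oxo-15-norlabd-12-en-18-yl icosanoate | O=C/C(C)=C/C[C@@H]1[C@@]2(C)[C@H](OC(C)=O)CC[C@@](C)(COC(=O)CCCCCCCCCCCCCCCCCCC)[C@@H]2CC[C@@]1(C)O
A1 | alternative 1 | ring A keto enoate: methyl (2E)-3-[2-(tert-butyldimethylsilyloxy)-5-(tert-butyldimethylsilyloxymethyl)-1,5-dimethyl-6-(3-oxobutyl)cyclohexyl]prop-2-enoate, configuration as in the SMILES | COC(=O)/C=C/[C@@]1(C)[C@H](O[Si](C)(C)C(C)(C)C)CC[C@@](C)(CO[Si](C)(C)C(C)(C)C)[C@@H]1CCC(C)=O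
A2 | alternative 1 | methyl 1β,18-bis(tert-butyldimethylsilyloxy)-8α-hydroxy-13,14,15,16-tetranorlabdan-12-oate | COC(=O)C[C@@H]1[C@@]2(C)[C@H](O[Si](C)(C)C(C)(C)C)CC[C@@](C)(CO[Si](C)(C)C(C)(C)C)[C@@H]2CC[C@@]1(C)O
A3 | alternative 2 | (3E,7E)-13-(benzyloxy)-11,12-epoxy-4,8,12-trimethyltrideca-3,7-dienoic acid, epoxide configuration as in the SMILES | OC(=O)C/C=C(\C)CC/C=C(\C)CC[C@@H]1O[C@@]1(C)COCc1ccccc1
A4 | alternative 2 | 3β-hydroxy-18-benzyloxysclareolide | O=C1C[C@@H]2[C@@]3(C)CC[C@H](O)[C@@](C)(COCc4ccccc4)[C@@H]3CC[C@@]2(C)O1
A5 | alternative 3 | ten-membered trans-1,10-epoxy-6-ketone with the C4, C8 and C9 substituents of the target (12-benzyloxy, 18-tert-butyldimethylsilyloxy, 8-triethylsilyloxy) | c1ccccc1COCC[C@@H]1[C@@]2(C)O[C@@H]2CC[C@@](C)(CO[Si](C)(C)C(C)(C)C)CC(=O)C[C@@]1(C)O[Si](CC)(CC)CC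
A6 | alternative 3 | 12-(benzyloxy)-18-(tert-butyldimethylsilyloxy)-1β-hydroxy-8α-(triethylsilyloxy)-13,14,15,16-tetranorlabdan-6-one | c1ccccc1COCC[C@@H]1[C@@]2(C)[C@H](O)CC[C@@](C)(CO[Si](C)(C)C(C)(C)C)[C@@H]2C(=O)C[C@@]1(C)O[Si](CC)(CC)CC
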